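Everything rests on making the benzo ring (ring A) of the coumarin from acyclic pieces. In ring A the ring oxygen O1 on C8a lies para to the C6 hydroxyl, the C7 hydroxyl is the neighbour of C6, and C4a carries the carbon chain: a hydroquinone monoether pattern, which a chromium carbene benzannulation creates directly. An α-ethoxyvinyl methoxycarbene complex is therefore combined with a terminal enyne that already carries the C3 aryl ether and a methyl ester cis to the alkyne. One operation forms C5–C6, C4a–C8a and C8–C8a, and the new C8a phenol closes the pyranone at O1–C2. Ether cleavage, MOM protection, a Heck coupling with an (R)-danshensu acrylate and acid deprotection complete the target.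

Key step: step 6

Assumption: sodium (R)-danshensu, the sodium salt of (2R)-3-(3,4-dihydroxyphenyl)-2-hydroxypropanoic acid, is taken as a commercial enantiopure starting material and is the source of the only stereocenter.

Step 1
Reactants: 1 ethyl vinyl ether; 2 chromium hexacarbonyl, Cr(CO)6
Product: 5 pentacarbonyl[(1-ethoxyvinyl)(methoxy)carbene]chromium, via 1-ethoxyvinyllithium 3 (not isolated), via lithium acylchromate 4 (not isolated)
Conditions: t-BuLi, THF, −78 → 0 °C; Cr(CO)6, Et2O, 0 °C → rt; then Me3OBF4, CH2Cl2, 0 °C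
Reagents that add atoms: trimethyloxonium tetrafluoroborate, C[O+](C)C.F[B-](F)(F)F
Why: α-Lithiation of the enol ether gives vinyllithium 3, which adds to a carbonyl ligand of Cr(CO)6 to give acylchromate 4, and hard O-methylation by the oxonium salt completes the classical Fischer carbene complex synthesis without creating a stereocenter.

Step 2
Reactants: 6 methyl 2-[bis(2,2,2-trifluoroethoxy)phosphoryl]acetate
Product: 7 methyl 2-[bis(2,2,2-trifluoroethoxy)phosphoryl]-2-diazoacetate
Conditions: p-ABSA (4-acetamidobenzenesulfonyl azide), DBU, MeCN, 0 °C → rt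
Reagents that add atoms: 4-acetamidobenzenesulfonyl azide, CC(=O)Nc1ccc(cc1)S(=O)(=O)N=[N+]=[N-]
Why: Regitz diazo transfer, in which the acidic methylene between phosphoryl and ester groups is deprotonated by DBU and takes the terminal N2 unit of the sulfonyl azide.

Step 3
Reactants: 7 methyl 2-[bis(2,2,2-trifluoroethoxy)phosphoryl]-2-diazoacetate; 8 4-bromo-2-methoxyphenol
Product: 9 methyl 2-[bis(2,2,2-trifluoroethoxy)phosphoryl]-2-(4-bromo-2-methoxyphenoxy)acetate (racemic)
Conditions: Rh2(OAc)4 (2 mol %), PhMe, 80 °C, slow addition of 7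
Reagents that add atoms: none
Why: Rhodium carbenoid O–H insertion, in which the phenol hydroxyl intercepts the electrophilic acceptor/acceptor carbenoid faster than arene or C–H pathways, the racemic center so formed being erased in step 4.

Step 4
Reactants: 9 methyl 2-[bis(2,2,2-trifluoroethoxy)phosphoryl]-2-(4-bromo-2-methoxyphenoxy)acetate; 10 3-(trimethylsilyl)propynal
Product: 11 methyl (E)-2-(4-bromo-2-methoxyphenoxy)-5-(trimethylsilyl)pent-2-en-4-ynoate (alkynyl group cis to the ester)
Conditions: KN(SiMe3)2, 18-crown-6, THF, −78 °C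
Reagents that add atoms: none
Why: Still–Gennari variant of the Horner–Wadsworth–Emmons olefination, whose kinetically controlled elimination from the trifluoroethyl phosphonate adduct should place the aldehyde-derived alkynyl group cis to the ester (the descriptor is E because the aryloxy oxygen outranks the ester carbon), as established for α-alkyl and α-halo reagents of this class, any (Z) isomer being removed by chromatography.

Step 5
Reactants: 11 methyl (E)-2-(4-bromo-2-methoxyphenoxy)-5-(trimethylsilyl)pent-2-en-4-ynoate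
Product: 12 methyl (E)-2-(4-bromo-2-methoxyphenoxy)pent-2-en-4-ynoate
Conditions: Bu4NF, AcOH, THF, −20 → 0 °C
Reagents that add atoms: none
Why: Fluoride-induced protodesilylation of the alkynylsilane, buffered with acetic acid so that the acceptor enyne and its double-bond geometry are not exposed to a free base.

Step 6
Reactants: 5 pentacarbonyl[(1-ethoxyvinyl)(methoxy)carbene]chromium; 12 methyl (E)-2-(4-bromo-2-methoxyphenoxy)pent-2-en-4-ynoate
Product: 15 3-(4-bromo-2-methoxyphenoxy)-7-ethoxy-6-methoxy-2H-chromen-2-one, via arene tricarbonylchromium complex 13 (not isolated), via hydroxycinnamate ester 14 (not isolated)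
Conditions: 5 (1.3 equiv), THF, 55 °C, Ar; then air, MeCN, rt; then TsOH·H2O (cat.), PhMe, 60 °C
Reagents that add atoms: none
Why: Thermal loss of one CO from 5 opens a coordination site for the terminal alkyne of 12, which inserts with its CH carbon bonding to the carbene carbon (C5–C6), and CO insertion then gives a chromium-bound dienylketene (C4a–C8a). This is the Dötz benzannulation of alkenyl(alkoxy)carbene chromium complexes (zerovalent chromium) with terminal alkynes, closest for α-alkoxyvinyl complexes made from lithiated enol ethers and for conjugated enynes as the alkyne partner. Ring A closes by 6π electrocyclization of the dienylketene (C8–C8a) and tautomerization to the chromium-bound 4-methoxyphenol 13, so that the ketene carbonyl becomes the C8a oxygen, the carbene methoxy the C6 substituent, the enol ether oxygen the C7 substituent and the alkyne substituent the chain on C4a. Air then releases the arene from chromium as 14, and the pyranone closes by 6-exo-trig addition–elimination of the C8a hydroxyl on the cis methyl ester (O1–C2) with loss of methanol. No stereocenter is formed. The step needs regioselective alkyne insertion, secured by the unsubstituted alkyne terminus that keeps the substituted carbon away from the carbene carbon, and an ester cis to the new aryl group, secured by the (E) geometry set in step 4; the aryl bromide and the trisubstituted enoate should be inert under these conditions.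

Step 7
Reactants: 15 3-(4-bromo-2-methoxyphenoxy)-7-ethoxy-6-methoxy-2H-chromen-2-one
Product: 16 3-(4-bromo-2-hydroxyphenoxy)-6,7-dihydroxy-2H-chromen-2-one
Conditions: BBr3 (excess), CH2Cl2, −78 °C → rt; then H2O
Reagents that add atoms: none
Why: Lewis acid ether cleavage, in which BBr3 coordinates each alkyl aryl ether oxygen and bromide removes the methyl or ethyl group by SN2, while the diaryl ether (no sp3 carbon on oxygen), the aryl bromide and the lactone are not attacked.

Step 8
Reactants: 16 3-(4-bromo-2-hydroxyphenoxy)-6,7-dihydroxy-2H-chromen-2-one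
Product: 17 3-[4-bromo-2-(methoxymethoxy)phenoxy]-6,7-bis(methoxymethoxy)-2H-chromen-2-one
Conditions: MOMCl, i-Pr2NEt, DMF, 0 °C → rt
Reagents that add atoms: chloromethyl methyl ether, COCCl
Why: Williamson-type O-alkylation of the three phenols by the reactive α-chloro ether gives acid-labile acetals that shield the catechol from oxidation and from binding palladium in step 11.

Step 9
Reactants: 18 sodium (2R)-3-(3,4-dihydroxyphenyl)-2-hydroxypropanoate (sodium danshensu)
Product: 19 methoxymethyl (2R)-3-[3,4-bis(methoxymethoxy)phenyl]-2-hydroxypropanoate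
Conditions: MOMCl (3.2 equiv), K2CO3, DMF, 0 °C, Ar
Reagents that add atoms: chloromethyl methyl ether, COCCl
Why: Chemoselective O-alkylation, since the carboxylate and the two phenoxides are alkylated under carbonate conditions at 0 °C whereas the neutral, electron-poor secondary hydroxyl should stay free, and the stereocenter is not touched.

Step 10
Reactants: 19 methoxymethyl (2R)-3-[3,4-bis(methoxymethoxy)phenyl]-2-hydroxypropanoate; 20 acryloyl chloride
Product: 21 methoxymethyl (2R)-2-(acryloyloxy)-3-[3,4-bis(methoxymethoxy)phenyl]propanoate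
Conditions: Et3N, DMAP (cat.), CH2Cl2, −20 → 0 °C
Reagents that add atoms: none
Why: Nucleophilic acyl substitution of the acid chloride by the secondary alcohol under amine/DMAP catalysis takes place at oxygen only, so the (R) configuration is retained.

Step 11
Reactants: 17 3-[4-bromo-2-(methoxymethoxy)phenoxy]-6,7-bis(methoxymethoxy)-2H-chromen-2-one; 21 methoxymethyl (2R)-2-(acryloyloxy)-3-[3,4-bis(methoxymethoxy)phenyl]propanoate
Product: 22 methoxymethyl (2R)-3-[3,4-bis(methoxymethoxy)phenyl]-2-{[(2E)-3-{4-[(6,7-bis(methoxymethoxy)-2-oxo-2H-chromen-3-yl)oxy]-3-(methoxymethoxy)phenyl}prop-2-enoyl]oxy}propanoate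
Conditions: Pd[P(t-Bu)3]2 (5 mol %), Cy2NMe, 1,4-dioxane, 70 °C
Reagents that add atoms: none
Why: Mizoroki–Heck reaction, in which zerovalent palladium with the bulky electron-rich phosphine inserts into the aryl–bromine bond at moderate temperature, syn carbopalladation of the acrylate and syn β-hydride elimination give the (E)-cinnamate, and the hindered amine is too weak a base to epimerize the α-acyloxy ester center.

Step 12
Reactants: 22 methoxymethyl (2R)-3-[3,4-bis(methoxymethoxy)phenyl]-2-{[(2E)-3-{4-[(6,7-bis(methoxymethoxy)-2-oxo-2H-chromen-3-yl)oxy]-3-(methoxymethoxy)phenyl}prop-2-enoyl]oxy}propanoate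
Product: 23 (2R)-3-(3,4-dihydroxyphenyl)-2-{[(2E)-3-{4-[(6,7-dihydroxy-2-oxo-2H-chromen-3-yl)oxy]-3-hydroxyphenyl}prop-2-enoyl]oxy}propanoic acid (CNP0318082.1)
Conditions: 3 M aq. HCl, THF, 45 °C
Reagents that add atoms: none
Why: Acid-catalysed acetal hydrolysis through oxocarbenium ions should remove the five aryl MOM ethers and the MOM ester in one operation, under which the cinnamate ester, the lactone and the base-sensitive stereocenter are stable.

Compound list
1 | ethyl vinyl ether | C=COCC | starting material
2 | chromium hexacarbonyl, Cr(CO)6 | O=C=[Cr](=C=O)(=C=O)(=C=O)(=C=O)=C=O | starting material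
3 | 1-ethoxyvinyllithium | [Li]C(=C)OCC | intermediate
4 | lithium pentacarbonyl[(1-ethoxyvinyl)(oxido)carbene]chromate (lithium acylchromate) | [Li+].[O-]C(=[Cr](=C=O)(=C=O)(=C=O)(=C=O)=C=O)C(=C)OCC | intermediate
5 | pentacarbonyl[(1-ethoxyvinyl)(methoxy)carbene]chromium | COC(=[Cr](=C=O)(=C=O)(=C=O)(=C=O)=C=O)C(=C)OCC | intermediate
6 | methyl 2-[bis(2,2,2-trifluoroethoxy)phosphoryl]acetate | COC(=O)CP(=O)(OCC(F)(F)F)OCC(F)(F)F | starting material
7 | methyl 2-[bis(2,2,2-trifluoroethoxy)phosphoryl]-2-diazoacetate | COC(=O)C(=[N+]=[N-])P(=O)(OCC(F)(F)F)OCC(F)(F)F | intermediate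
8 | 4-bromo-2-methoxyphenol | COc1cc(Br)ccc1O | starting material
9 | methyl 2-[bis(2,2,2-trifluoroethoxy)phosphoryl]-2-(4-bromo-2-methoxyphenoxy)acetate (racemic) | COC(=O)C(Oc1ccc(Br)cc1OC)P(=O)(OCC(F)(F)F)OCC(F)(F)F | intermediate
10 | 3-(trimethylsilyl)propynal | C[Si](C)(C)C#CC=O | starting material
11 | methyl (E)-2-(4-bromo-2-methoxyphenoxy)-5-(trimethylsilyl)pent-2-en-4-ynoate | C[Si](C)(C)C#C/C=C(/Oc1ccc(Br)cc1OC)C(=O)OC | intermediate
12 | methyl (E)-2-(4-bromo-2-methoxyphenoxy)pent-2-en-4-ynoate | C#C/C=C(/Oc1ccc(Br)cc1OC)C(=O)OC | intermediate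
13 | tricarbonyl{η6-[methyl (E)-2-(4-bromo-2-methoxyphenoxy)-3-(4-ethoxy-2-hydroxy-5-methoxyphenyl)prop-2-enoate]}chromium (ring A bound η6 to the Cr(CO)3 fragment, which is written as a separate fragment in the SMILES) | COC(=O)/C(Oc1ccc(Br)cc1OC)=C\c1cc(OC)c(OCC)cc1O.O=C=[Cr](=C=O)=C=O | intermediate
14 | methyl (E)-2-(4-bromo-2-methoxyphenoxy)-3-(4-ethoxy-2-hydroxy-5-methoxyphenyl)prop-2-enoate (aryl group cis to the ester) | COC(=O)/C(Oc1ccc(Br)cc1OC)=C\c1cc(OC)c(OCC)cc1O | intermediate
15 | 3-(4-bromo-2-methoxyphenoxy)-7-ethoxy-6-methoxy-2H-chromen-2-one | CCOc1cc2oc(=O)c(Oc3ccc(Br)cc3OC)cc2cc1OC | intermediate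
16 | 3-(4-bromo-2-hydroxyphenoxy)-6,7-dihydroxy-2H-chromen-2-one | O=c1oc2cc(O)c(O)cc2cc1Oc1ccc(Br)cc1O | intermediate
17 | 3-[4-bromo-2-(methoxymethoxy)phenoxy]-6,7-bis(methoxymethoxy)-2H-chromen-2-one | COCOc1cc2oc(=O)c(Oc3ccc(Br)cc3OCOC)cc2cc1OCOC | intermediate
18 | sodium (2R)-3-(3,4-dihydroxyphenyl)-2-hydroxypropanoate (sodium danshensu) | O[C@H](Cc1ccc(O)c(O)c1)C(=O)[O-].[Na+] | starting material
19 | methoxymethyl (2R)-3-[3,4-bis(methoxymethoxy)phenyl]-2-hydroxypropanoate | O[C@H](Cc1ccc(OCOC)c(OCOC)c1)C(=O)OCOC | intermediate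
20 | acryloyl chloride | C=CC(=O)Cl | starting material
21 | methoxymethyl (2R)-2-(acryloyloxy)-3-[3,4-bis(methoxymethoxy)phenyl]propanoate | C=CC(=O)O[C@H](Cc1ccc(OCOC)c(OCOC)c1)C(=O)OCOC | intermediate
22 | methoxymethyl (2R)-3-[3,4-bis(methoxymethoxy)phenyl]-2-{[(2E)-3-{4-[(6,7-bis(methoxymethoxy)-2-oxo-2H-chromen-3-yl)oxy]-3-(methoxymethoxy)phenyl}prop-2-enoyl]oxy}propanoate | O=C(/C=C/c1ccc(Oc2cc3cc(OCOC)c(OCOC)cc3oc2=O)c(OCOC)c1)O[C@H](Cc1ccc(OCOC)c(OCOC)c1)C(=O)OCOC | intermediate
23 | (2R)-3-(3,4-dihydroxyphenyl)-2-{[(2E)-3-{4-[(6,7-dihydroxy-2-oxo-2H-chromen-3-yl)oxy]-3-hydroxyphenyl}prop-2-enoyl]oxy}propanoic acid | O=C(/C=C/c1ccc(Oc2cc3cc(O)c(O)cc3oc2=O)c(O)c1)O[C@H](Cc1ccc(O)c(O)c1)C(=O)O | target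

Total step count: 12.
Longest linear sequence: 9 steps (steps 2, 3, 4, 5, 6, 7, 8, 11 and 12, counted from compound 6).

Steps most likely to fail

1. Step 6. Alkyne insertion may stall or be diverted because the alkyne is conjugated to an acceptor alkene (oligomerisation of the enyne, cyclobutenone or furan formation instead of benzannulation). The α-alkoxyvinyl carbene complex may also decompose thermally before it is consumed. The fallback sets out from phosphonate 9 and builds the coumarin on a preformed arene. Still–Gennari-type olefination of 9 with commercial 2-hydroxy-4,5-dimethoxybenzaldehyde F1 (K2CO3, 18-crown-6, PhMe, rt → 60 °C) should place the ester cis to the phenoxide. The phenoxide should lactonize in the same flask to 3-(4-bromo-2-methoxyphenoxy)-6,7-dimethoxy-2H-chromen-2-one F2. BBr3 in CH2Cl2 then cleaves its three methyl ethers, and the route is rejoined at triol 16.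

2. Step 4. Equilibration of the phosphonate–aldehyde adducts before elimination would erode the kinetic geometry and deliver the isomer with the alkyne trans to the ester, which cannot lactonize in step 6. The fallback sets out from 9 and 10 as before but carries the other geometric isomer, methyl (Z)-2-(4-bromo-2-methoxyphenoxy)-5-(trimethylsilyl)pent-2-en-4-ynoate F3, forward. Desilylation (Bu4NF, AcOH, THF) should give methyl (Z)-2-(4-bromo-2-methoxyphenoxy)pent-2-en-4-ynoate F4. Benzannulation of F4 with 5 followed by air should give the open-chain methyl (Z)-2-(4-bromo-2-methoxyphenoxy)-3-(4-ethoxy-2-hydroxy-5-methoxyphenyl)prop-2-enoate F5. Irradiation at 365 nm in MeCN then isomerizes the cinnamate double bond; the cis form is drained irreversibly by lactonization, as in the classical photochemical conversion of o-hydroxycinnamates into coumarins. The route is rejoined at coumarin 15.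

3. Step 11. Slow oxidative addition into the electron-rich aryl bromide may call for temperatures at which the acrylate polymerizes or its MOM ester is lost. The fallback sets out from 17 and couples it with acrylic acid instead (Pd(OAc)2, P(o-tol)3, Et3N, DMF, 100 °C). This partner tolerates forcing conditions because it carries neither a stereocenter nor a labile ester, and should give (2E)-3-{4-[(6,7-bis(methoxymethoxy)-2-oxo-2H-chromen-3-yl)oxy]-3-(methoxymethoxy)phenyl}prop-2-enoic acid F6. Steglich esterification of F6 with alcohol 19 (EDC·HCl, DMAP, CH2Cl2, 0 °C → rt) then comes back to the route at 22.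

Further compounds
F1 | step 6 | 2-hydroxy-4,5-dimethoxybenzaldehyde | COc1cc(O)c(C=O)cc1OC
F2 | step 6 | 3-(4-bromo-2-methoxyphenoxy)-6,7-dimethoxy-2H-chromen-2-one | COc1cc2oc(=O)c(Oc3ccc(Br)cc3OC)cc2cc1OC
F3 | step 4 | methyl (Z)-2-(4-bromo-2-methoxyphenoxy)-5-(trimethylsilyl)pent-2-en-4-ynoate | C[Si](C)(C)C#C/C=C(\Oc1ccc(Br)cc1OC)C(=O)OC
F4 | step 4 | methyl (Z)-2-(4-bromo-2-methoxyphenoxy)pent-2-en-4-ynoate | C#C/C=C(\Oc1ccc(Br)cc1OC)C(=O)OC
F5 | step 4 | methyl (Z)-2-(4-bromo-2-methoxyphenoxy)-3-(4-ethoxy-2-hydroxy-5-methoxyphenyl)prop-2-enoate | COC(=O)/C(Oc1ccc(Br)cc1OC)=C/c1cc(OC)c(OCC)cc1O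
F6 | step 11 | (2E)-3-{4-[(6,7-bis(methoxymethoxy)-2-oxo-2H-chromen-3-yl)oxy]-3-(methoxymethoxy)phenyl}prop-2-enoic acid | OC(=O)/C=C/c1ccc(Oc2cc3cc(OCOC)c(OCOC)cc3oc2=O)c(OCOC)c1
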